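Take the settings one at a time and reckon each by hand. I had this to go on:

in all of them: substrate 0.82 M

| flask | partner | remark | time |
|---|---|---|---|
| birch | 0.33 M | run made earlier |  |
| elm | 0.49 M | run made earlier |  |
| flask | 0.656 M |  | 6.0 min |

| run | time / min | target / % |
|---|---|---|
| birch | 0.167 | 10 |
| birch | 0.333 | 15 |
| birch | 1.00 | 8 |
| birch | 4.00 | 5 |
| elm | 0.167 | 11 |
| elm | 0.333 | 20 |
| elm | 1.00 | 7 |
| elm | 4.00 | 5 |

(standard deviation of a reading: 1.5 percentage points)

- on the list of suspects stand: substrate <-> open intermediate; partner -> second intermediate; open intermediate + second intermediate -> target; target <-> isomer of the product

- the moment within 6.0 min at which there is most target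
- the amount of target, in percent of the substrate charged, at that time

Time came first. In the birch and elm runs target stood highest at 0.333 min and had fallen to 5% in both by 4.00 min, so I expected the longer 6.0 min of the new flask to bring no higher peak, and I placed that peak near 0.333 min, before 1.00 min.

Partner came next. In the new flask it is the limiting reagent, with 0.656 M against 0.82 M of substrate, and the suspected path takes one of each into target. The elm run gave 0.335 for what I called the catch, the moles of target at the highest reading per mole of partner charged, and the birch run gave 0.373. Proportion was the large part and the fall in catch the correction, though each reading carries 1.5 percentage points, so that fall may be scatter. Holding the elm catch gave 26.8% for the new flask, and continuing the fall in a straight line gave 23.6%. I committed to that span.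

The forecast gave 26% at 0.38 min, on the ground that “Peak height increases with partner”.

The simulation gave 25.0% at 0.415 min, a catch of 0.312. From the birch run, changing the time left the best at 15.8%, while changing the partner raised it to 25.0%.

    substrate ⇌ open intermediate (K = 3.60, k = 0.0470 /s)
    partner → second intermediate (k = 0.170 /s)
    open intermediate + second intermediate → target (k = 0.330 /M/s)
    target ⇌ isomer of the product (K = 12.0, k = 0.0650 /s)

At 0.247 min in the flask, target had a half-life of 0.18 min by the forward step to isomer of the product, shorter than the 0.22 min of second intermediate on its way into target. A neighbour flask charged with 1.1 M of partner reached 29.7%, a lower catch of 0.221.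

The data are simulated for substances that don't exist, noise included.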